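## Structural features

The target is a flavone. Benzo ring A is fused to the 4-pyrone ring C (O1, C2, C3, C4, C4a, C8a), and aryl ring B is attached to C2 through the C2–C1' single bond. There is no stereocentre and no stereogenic double bond, so no two stereocentres stand next to each other and the whole problem lies in the oxygen pattern. That pattern is methoxy at C3, C7, C2' and C4' and free hydroxyl at C6 and C5'. Rings A and B are both 1,2,4-trioxygenated, and each free phenol has a methoxy neighbour (C7, C4') from which it must be told apart. The fragile groups are the two para-alkoxyphenols, which are sensitive to oxidants and electrophiles, and the C2–C3 double bond, which forcing reduction can saturate. The real difficulty is to bring in the oxygen at C3 and to finish with exactly two of six oxygens unmethylated. The key step uses the fact that C3 carries oxygen while O1 is bonded to C2. In the isomeric five-membered benzofuranone the phenolic oxygen sits on the carbon that becomes C3 and the future C2 is an exocyclic benzylidene carbon, so moving that oxygen across while a new oxygen takes its place gives ring C with the 3-hydroxy pattern.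

## Logic of the disconnections

19 ⇒ 18. No skeletal bond is cut; the O–H bonds at C6 and C5' are exchanged for O–CH2Ph bonds. The two phenols would not survive bromine, alkali and air earlier on, and hydrogenolysis releases both at once while leaving the four methyl ethers alone. From 18 backwards every oxygen is either methylated or benzylated, so no step has to choose between hydroxyl groups. The forward step must cleave two benzyl ethers without saturating C2–C3.

18 ⇒ 16 + 17. The O–CH3 bond at C3 is cut. The ring expansion leaves C3 as a free enolic hydroxyl, and in 16 it is the only OH. The gain is an alkylation that needs no selectivity. The demand is an ordinary carbonate-mediated O-methylation of an acidic, hydrogen-bonded hydroxyl.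

16 ⇒ 13. O1–C2 and C3–OH are cut and ring C is contracted to the five-membered furanone. This removes the pyrone ring and the C3 oxygen in one retro-step and exposes an aldol-type enone. One ring, two bonds and one oxidation are traded for a double bond. Forward, bromine must add to the exocyclic alkene only, and the dibromide must rearrange in alkali before it solvolyses or loses bromine. Keeping both future phenols benzylated in 13 ensures that no free phenol meets bromine.

13 ⇒ 12 + 7. The exocyclic C=C is cut. It is an aldol condensation retron that divides the molecule into ring A and ring B halves of similar size. The gain is convergence. The demand is condensation under equilibrating base to the Z isomer, whose geometry is lost again in the next step.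

12 ⇒ 10 + 4. The ring O–CH2 bond and the O–benzyl bond at C5 are cut. Placing benzylation after ring A acylation means that no benzyl ether has to withstand a Lewis acid, which is the change made here in how the ring-expansion precursor is assembled. The gain is an open-chain α-chloro ketone with two phenols. The demand is that the hydroxyl ortho to the ketone closes the ring and the other is alkylated on oxygen, not the methylene on carbon.

10 ⇒ 8 + 9. The aryl–C(=O) bond is cut. The acyl carbon sits para to the methoxy group and ortho to a hydroxyl of 8, the most electron-rich position. The gain is two purchasable compounds. The demand is regioselective C-acylation of an oxidation-sensitive diol.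

7 ⇒ 5. The aryl–CHO bond is cut. The formyl group stands para to one methoxy and ortho to the other, the natural site of electrophilic formylation. The demand is regiocontrol and survival of the benzyl ether.

5 ⇒ 3 + 4. The O–CH2Ph bond is cut, a plain phenol alkylation with no competing site.

3 ⇒ 1. The aryl C–O bond is traced back to an aryl–CHO bond. An aldehyde carbon is exchanged for oxygen on a cheap dimethoxybenzaldehyde. The demand is aryl rather than hydride migration in the peracid oxidation, which the electron-rich ring secures.

## Other disconnections considered

Alternative 1: The cut runs through C8a–O1 and C4a–C4, so ring A arrives as an aryne and the rest as an acid. The ortho-hydroxyaryl ketone A1 is traced back to the silyl triflate A2 and the α-methoxycinnamic acid A3.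
- Forward step: CsF would unmask the aryne from A2. The carboxylate of A3 would add at the aryne carbon remote from chlorine (future C8a), and the aryl anion next to chlorine (future C4a) would take over the acyl group. Oxidative closure of A1 (I2, DMSO) would form O1–C2 and give the 5-chloroflavone A4, and one hydrogenolysis would remove chlorine and both benzyl groups.
- In its favour: the C3 methoxy group comes in with A3, so no flavonol has to be methylated, and no bromine comes near ring B.
- Against it: A2 is a pentasubstituted benzene whose chlorine serves only to steer the addition and must later be removed. The acyl shift must outrun proton transfer from the acid (plain O-arylation) and conjugate addition of the aryl anion to the cinnamoyl double bond.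
- Structure: both plans reach the same oxygen pattern with the same benzyl protection.
- Mechanism: the aryne plan rests on inductive regiocontrol and on an acyl transfer with little precedent for an α-alkoxy unsaturated acid. The chosen plan rests on a named ring expansion whose weak point is the labile dibromide.
- Step economy: it is the equal of the chosen plan after the key step (two operations). It is clearly longer before it, at an estimated five or six operations to A2 and two more from 7 to A3.

Alternative 2: Ring C is cut at C4a–C4, C4–C3 and O1–C2, leading from the flavone A5 back to the iodophenol A6, carbon monoxide and the ring B alkyne A7.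
- Forward step: PdCl2(PPh3)2 under CO with diethylamine would perform oxidative addition into C–I, CO insertion, acyl–alkynyl coupling and amine-assisted 6-endo closure.
- In its favour: three components are joined in one step, the conditions leave benzyl and methyl ethers alone, and the ring A regiochemistry is fixed by the iodine. On convergence and functional-group tolerance it is the better plan.
- Against it: A5 has no oxygen at C3. It must be introduced afterwards (C3 metalation and borate oxidation, or dioxirane oxidation) to reach 16, so three operations follow the key step where the chosen plan needs two. A 5-exo closure would give the five-membered isomer 13, and CO gas adds handling risk.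
- Structure: both plans use 7, since A7 is one homologation away from it.
- Mechanism: the elementary steps of the carbonylative annulation depend less on the substituent pattern than the ring expansion does, a point in its favour. The chosen key step is better in delivering the C3 oxygen in the same operation that closes ring C.
- Step economy: an estimated eleven to twelve operations against nine.

Alternative 3: Ring B is cut at C5'–C6', C1'–C2' and C2'–C3', leading from the 2'-hydroxyflavone A8 back to the 2-ethynylchromone A9 and the carbene complex A10, (CO)5Cr=C(OCH2Ph)C(OCH3)=CH2.
- Forward step: heating A9 with A10 would insert the alkyne into the Cr=C bond, insert CO to a vinylketene, and electrocyclise to the phenol, with OH at C2' para to the benzyloxy group. O-methylation of A8 would then give 18.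
- In its favour: the ring B oxygen pattern is written into the carbene with unambiguous regiochemistry, and the C3 methoxy group is already in place. The endgame is the equal of the chosen one, methylation then hydrogenolysis through the same compound 18.
- Against it: it builds by organometallic benzannulation a ring that three conventional steps deliver from a cheap aldehyde. A9 is an electron-poor conjugated alkyne, a reluctant and side-reaction-prone partner. A10 needs stoichiometric zerovalent chromium from Cr(CO)6 and an awkward O-benzylation. The fully substituted chromone A9 must be built first.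
- Structure: the chosen plan uses ring B as a building block, this one uses ring A and ring C.
- Mechanism: regiocontrol in the benzannulation is at least as secure as in the ring expansion, a point on which it is the better.
- Step economy: the chosen plan is clearly shorter and avoids chromium waste.

Key step: step 7

Remark on the chemistry: 2-methoxyhydroquinone (8) is taken as a purchased starting material; it is also the Dakin oxidation product of vanillin.
Remark on the chemistry: the dibromide 14 is expected as a mixture of racemic diastereomers and is written without configuration, because both centres are destroyed in the same step.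
Remark on the chemistry: benzofuranone positions C5 and C6 of 13 become flavone positions C6 and C7, so 13 carries the benzyl ethers and methoxy groups exactly where the target needs them.

## Route

Step 1
Reactants: 1 2,4-dimethoxybenzaldehyde
Product: 3 2,4-dimethoxyphenol, via 2,4-dimethoxyphenyl formate 2 (not isolated)
Conditions: mCPBA, CH2Cl2, 0 °C → rt; aq NaHCO3 wash; then K2CO3 (cat.), MeOH, rt
Reagents that add atoms: mCPBA (3-chloroperoxybenzoic acid), OOC(=O)c1cccc(Cl)c1
Why: Baeyer–Villiger (Dakin-type) oxidation; the electron-rich dimethoxyphenyl group migrates to oxygen in preference to hydrogen, and the aryl formate is cleaved by base-catalysed methanolysis.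

Step 2
Reactants: 3 2,4-dimethoxyphenol; 4 benzyl bromide
Product: 5 1-benzyloxy-2,4-dimethoxybenzene
Conditions: BnBr, K2CO3, DMF, rt
Reagents that add atoms: benzyl bromide (4), BrCc1ccccc1
Why: Williamson ether synthesis of a phenoxide with a benzylic halide; 3 has no other nucleophilic site.

Step 3
Reactants: 5 1-benzyloxy-2,4-dimethoxybenzene
Product: 7 5-benzyloxy-2,4-dimethoxybenzaldehyde, via aryl iminium chloride 6 (not isolated)
Conditions: POCl3, DMF, 0 → 70 °C; then aq NaOAc, rt
Reagents that add atoms: N,N-dimethylformamide, CN(C)C=O; water, O
Why: Vilsmeier–Haack formylation; C5 of 5 is para to the 2-methoxy and ortho to the 4-methoxy group, the most activated and least hindered site and the one at which 1,2,4-trialkoxybenzenes are formylated, and an aryl benzyl ether tolerates the chloroiminium reagent.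

Step 4
Reactants: 8 2-methoxyhydroquinone (2-methoxybenzene-1,4-diol); 9 chloroacetic acid
Product: 10 2-chloro-1-(2,5-dihydroxy-4-methoxyphenyl)ethanone
Conditions: ClCH2CO2H, BF3·OEt2, 80 °C, N2; then H2O
Reagents that add atoms: chloroacetic acid (9), OC(=O)CCl
Why: BF3-promoted Friedel–Crafts acylation of a phenol with a carboxylic acid; C5 of 8 is para to the methoxy group and ortho to a hydroxyl and therefore the most nucleophilic carbon, and the chelated ortho-hydroxy ketone formed is deactivated towards a second acylation.

Step 5
Reactants: 10 2-chloro-1-(2,5-dihydroxy-4-methoxyphenyl)ethanone; 4 benzyl bromide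
Product: 12 5-benzyloxy-6-methoxybenzofuran-3(2H)-one, via 5-hydroxy-6-methoxybenzofuran-3(2H)-one 11 (not isolated)
Conditions: K2CO3, DMF, rt, N2; then BnBr (1.05 equiv), rt
Reagents that add atoms: benzyl bromide (4), BrCc1ccccc1
Why: The phenoxide ortho to the ketone displaces chloride intramolecularly (5-exo-tet) to close the furanone, and the remaining C5 phenoxide is then O-benzylated (Williamson); with one equivalent of halide, O-alkylation of the phenoxide should outpace C-alkylation of the less populated enolate.

Step 6
Reactants: 12 5-benzyloxy-6-methoxybenzofuran-3(2H)-one; 7 5-benzyloxy-2,4-dimethoxybenzaldehyde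
Product: 13 (Z)-5-benzyloxy-2-(5-benzyloxy-2,4-dimethoxybenzylidene)-6-methoxybenzofuran-3(2H)-one
Conditions: KOH, MeOH, rt → 50 °C
Reagents that add atoms: none
Why: Aldol condensation (Claisen–Schmidt type) of the acidic C2 methylene with a non-enolisable aldehyde, with E1cB dehydration; the Z isomer, with ring B on the side of the ring oxygen and away from the carbonyl, is the thermodynamic product under these equilibrating conditions.

Step 7
Reactants: 13 (Z)-5-benzyloxy-2-(5-benzyloxy-2,4-dimethoxybenzylidene)-6-methoxybenzofuran-3(2H)-one
Product: 16 6,5'-bis(benzyloxy)-3-hydroxy-7,2',4'-trimethoxyflavone, via aurone dibromide 14 (not isolated), via bromo diketone phenoxide 15 (not isolated)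
Conditions: PyHBr3 (1.0 equiv), CH2Cl2, −20 °C; then THF, 2 M aq KOH, 0 °C → rt; then AcOH
Reagents that add atoms: potassium hydroxide, [K+].[OH-]
Why: Auwers ring expansion, the closest precedent being the conversion of aurone dibromides into flavonols by alkali. One equivalent of bromine from pyridinium tribromide attacks C2 of the exocyclic alkene, the carbon to which ring B pushes electron density, and bromide traps the 2',4'-dimethoxybenzylic cation to give 14 as a diastereomer mixture. Hydroxide then exchanges the bromide on the ketal-type carbon with assistance from the ring-oxygen lone pair, and the hemiketal collapses by C–O cleavage to the phenoxide of diketone 15, which leaves the new oxygen on the carbon destined to be C3. The phenoxide displaces the activated benzylic bromide in a 6-exo-tet closure that forms O1–C2 and ring C, and the keto tautomer of 16 so formed enolises to the aromatic 3-hydroxy-4-pyrone. No stereocentre is created in the product; the centres of 14 and 15 are consumed, so their configuration needs no control. Selectivity for alkene addition over nuclear bromination of the trioxygenated rings rests on the higher nucleophilicity of the donor-substituted styrene-type double bond, the buffered solid bromine source, exact stoichiometry and low temperature. Premature ionisation of the doubly activated benzylic bromide is countered by not isolating 14 and by running the base stage in THF–water, so that no alcohol competes with hydroxide and the phenoxide. Benzyl and methyl ethers are inert to both stages.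

Step 8
Reactants: 16 6,5'-bis(benzyloxy)-3-hydroxy-7,2',4'-trimethoxyflavone; 17 iodomethane
Product: 18 6,5'-bis(benzyloxy)-3,7,2',4'-tetramethoxyflavone
Conditions: MeI, K2CO3, acetone, reflux
Reagents that add atoms: iodomethane (17), CI
Why: Williamson O-methylation of the acidic enolic C3 hydroxyl, the only free OH in 16.

Step 9
Reactants: 18 6,5'-bis(benzyloxy)-3,7,2',4'-tetramethoxyflavone
Product: 19 6,5'-dihydroxy-3,7,2',4'-tetramethoxyflavone
Conditions: H2 (1 atm), 10% Pd/C, EtOAc–MeOH, rt
Reagents that add atoms: none
Why: Catalytic hydrogenolysis of aryl benzyl ethers; the methyl ethers and the 3-methoxychromone are inert under these mild conditions, and both phenols are released together.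

## Compound list

1 | 2,4-dimethoxybenzaldehyde | COc1ccc(C=O)c(OC)c1 | starting material
2 | 2,4-dimethoxyphenyl formate (not isolated) | COc1ccc(OC=O)c(OC)c1 | intermediate
3 | 2,4-dimethoxyphenol | COc1ccc(O)c(OC)c1 | intermediate
4 | benzyl bromide | BrCc1ccccc1 | starting material
5 | 1-benzyloxy-2,4-dimethoxybenzene | COc1ccc(OCc2ccccc2)c(OC)c1 | intermediate
6 | [(5-benzyloxy-2,4-dimethoxyphenyl)methylidene]dimethylammonium chloride (not isolated) | C[N+](C)=Cc1cc(OCc2ccccc2)c(OC)cc1OC.[Cl-] | intermediate
7 | 5-benzyloxy-2,4-dimethoxybenzaldehyde | COc1cc(OC)c(OCc2ccccc2)cc1C=O | intermediate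
8 | 2-methoxyhydroquinone (2-methoxybenzene-1,4-diol) | COc1cc(O)ccc1O | starting material
9 | chloroacetic acid | OC(=O)CCl | starting material
10 | 2-chloro-1-(2,5-dihydroxy-4-methoxyphenyl)ethanone | COc1cc(O)c(C(=O)CCl)cc1O | intermediate
11 | 5-hydroxy-6-methoxybenzofuran-3(2H)-one (not isolated) | COc1cc2OCC(=O)c2cc1O | intermediate
12 | 5-benzyloxy-6-methoxybenzofuran-3(2H)-one | COc1cc2OCC(=O)c2cc1OCc1ccccc1 | intermediate
13 | (Z)-5-benzyloxy-2-(5-benzyloxy-2,4-dimethoxybenzylidene)-6-methoxybenzofuran-3(2H)-one | O=C1c2cc(OCc3ccccc3)c(OC)cc2O/C1=C\c1cc(OCc2ccccc2)c(OC)cc1OC | intermediate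
14 | 5-benzyloxy-2-bromo-2-[bromo(5-benzyloxy-2,4-dimethoxyphenyl)methyl]-6-methoxybenzofuran-3(2H)-one (racemic diastereomer mixture, not isolated) | O=C1c2cc(OCc3ccccc3)c(OC)cc2OC1(Br)C(Br)c1cc(OCc2ccccc2)c(OC)cc1OC | intermediate
15 | 3-bromo-1-(5-benzyloxy-2-hydroxy-4-methoxyphenyl)-3-(5-benzyloxy-2,4-dimethoxyphenyl)propane-1,2-dione (racemic, present as its potassium phenoxide, not isolated) | COc1cc(O)c(C(=O)C(=O)C(Br)c2cc(OCc3ccccc3)c(OC)cc2OC)cc1OCc1ccccc1 | intermediate
16 | 6,5'-bis(benzyloxy)-3-hydroxy-7,2',4'-trimethoxyflavone | COc1cc(OC)c(-c2oc3cc(OC)c(OCc4ccccc4)cc3c(=O)c2O)cc1OCc1ccccc1 | intermediate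
17 | iodomethane | CI | starting material
18 | 6,5'-bis(benzyloxy)-3,7,2',4'-tetramethoxyflavone | COc1cc(OC)c(-c2oc3cc(OC)c(OCc4ccccc4)cc3c(=O)c2OC)cc1OCc1ccccc1 | intermediate
19 | 6,5'-dihydroxy-3,7,2',4'-tetramethoxyflavone | COc1cc(OC)c(-c2oc3cc(OC)c(O)cc3c(=O)c2OC)cc1O | target

## Step count and least certain steps

Total: 9 steps. Longest linear sequence: 7 steps (steps 1, 2, 3, 6, 7, 8, 9); the ring A branch (steps 4, 5) joins at step 6.

Step 7 (key step). The most likely failures are nuclear bromination of ring B in competition with addition, and ionisation of the benzylic C–Br bond before hydroxide has opened the furanone. The latter would lead to solvolysis, loss of bromine back to the alkene, or elimination of HBr, all favoured by the 2',4'-dimethoxy substitution. The fallback is the Algar–Flynn–Oyamada route, which sets out from 8 and 7 and comes back at 16: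
- 8 would be acetylated at the same ring position with AcOH in BF3·OEt2 to give 1-(2,5-dihydroxy-4-methoxyphenyl)ethanone F1.
- Benzyl bromide 4 and K2CO3 in acetone would alkylate the non-chelated C5 hydroxyl to give 1-(5-benzyloxy-2-hydroxy-4-methoxyphenyl)ethanone F2.
- Claisen–Schmidt condensation with 7 (KOH, EtOH) would give (E)-1-(5-benzyloxy-2-hydroxy-4-methoxyphenyl)-3-(5-benzyloxy-2,4-dimethoxyphenyl)prop-2-en-1-one F3.
- Alkaline H2O2 in MeOH would close and oxidise it to 16. A chalcone with no substituent next to the carbonyl on ring A is the case in which this reaction gives flavonols.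

Step 4. Acylation could go to oxygen or to another ring carbon, and the hydroquinone could be oxidised in hot Lewis acid. The fallback sets out from 3 and comes back at 10. It uses a ring that is not a free hydroquinone and lets chelation decide which methoxy group is lost:
- Acetylation (Ac2O, pyridine) would give 2,4-dimethoxyphenyl acetate F4.
- Chloroacetyl chloride with AlCl3 in CH2Cl2 would acylate para to the 2-methoxy group and cleave the methoxy group ortho to the new ketone, giving 5-(chloroacetyl)-4-hydroxy-2-methoxyphenyl acetate F5.
- Acid methanolysis (HCl, MeOH) would remove the acetate to give 10.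

Step 5. C-benzylation at the furanone methylene, or base-induced self-condensation and air oxidation of the furanone, could compete while the phenol is alkylated. The fallback changes the order so that the benzyl group goes on when no acidic methylene is left. It sets out from 10 and comes back at 13:
- NaOAc in EtOH at reflux would give 11, this time isolated.
- Acid-catalysed condensation with 7 (HCl, AcOH, rt) would give (Z)-2-(5-benzyloxy-2,4-dimethoxybenzylidene)-5-hydroxy-6-methoxybenzofuran-3(2H)-one F6.
- BnBr and K2CO3 in DMF would give 13.

Step 9. Hydrogenolysis could stall through catalyst poisoning by halide carried over from earlier steps, or forcing it could saturate the C2–C3 double bond. The fallback replaces hydrogenolysis by Lewis-acid dealkylation: BCl3 with pentamethylbenzene as benzyl-cation scavenger in CH2Cl2 at −78 °C, from 18 directly to 19. At that temperature aryl methyl ethers and the 3-methoxy group should be retained. It makes no new compound (F0).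

## Further compounds

F1 | step 7 | 1-(2,5-dihydroxy-4-methoxyphenyl)ethanone | COc1cc(O)c(C(C)=O)cc1O
F2 | step 7 | 1-(5-benzyloxy-2-hydroxy-4-methoxyphenyl)ethanone | COc1cc(O)c(C(C)=O)cc1OCc1ccccc1
F3 | step 7 | (E)-1-(5-benzyloxy-2-hydroxy-4-methoxyphenyl)-3-(5-benzyloxy-2,4-dimethoxyphenyl)prop-2-en-1-one | COc1cc(O)c(C(=O)/C=C/c2cc(OCc3ccccc3)c(OC)cc2OC)cc1OCc1ccccc1
F4 | step 4 | 2,4-dimethoxyphenyl acetate | COc1ccc(OC(C)=O)c(OC)c1
F5 | step 4 | 5-(chloroacetyl)-4-hydroxy-2-methoxyphenyl acetate | COc1cc(O)c(C(=O)CCl)cc1OC(C)=O
F6 | step 5 | (Z)-2-(5-benzyloxy-2,4-dimethoxybenzylidene)-5-hydroxy-6-methoxybenzofuran-3(2H)-one | O=C1c2cc(O)c(OC)cc2O/C1=C\c1cc(OCc2ccccc2)c(OC)cc1OC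
F0 | step 9 | none | none
A1 | alternative 1 | (Z)-1-(3-benzyloxy-2-chloro-6-hydroxy-4-methoxyphenyl)-3-(5-benzyloxy-2,4-dimethoxyphenyl)-2-methoxyprop-2-en-1-one | CO/C(C(=O)c1c(O)cc(OC)c(OCc2ccccc2)c1Cl)=C\c1cc(OCc2ccccc2)c(OC)cc1OC
A2 | alternative 1 | 3-benzyloxy-2-chloro-4-methoxy-6-(trimethylsilyl)phenyl trifluoromethanesulfonate | C[Si](C)(C)c1cc(OC)c(OCc2ccccc2)c(Cl)c1OS(=O)(=O)C(F)(F)F
A3 | alternative 1 | (Z)-3-(5-benzyloxy-2,4-dimethoxyphenyl)-2-methoxyprop-2-enoic acid | CO/C(C(=O)O)=C\c1cc(OCc2ccccc2)c(OC)cc1OC
A4 | alternative 1 | 6,5'-bis(benzyloxy)-5-chloro-3,7,2',4'-tetramethoxyflavone | COc1cc(OC)c(-c2oc3cc(OC)c(OCc4ccccc4)c(Cl)c3c(=O)c2OC)cc1OCc1ccccc1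
A5 | alternative 2 | 6,5'-bis(benzyloxy)-7,2',4'-trimethoxyflavone | COc1cc(OC)c(-c2cc(=O)c3cc(OCc4ccccc4)c(OC)cc3o2)cc1OCc1ccccc1
A6 | alternative 2 | 4-benzyloxy-2-iodo-5-methoxyphenol | COc1cc(O)c(I)cc1OCc1ccccc1
A7 | alternative 2 | 1-benzyloxy-5-ethynyl-2,4-dimethoxybenzene | COc1cc(OC)c(OCc2ccccc2)cc1C#C
A8 | alternative 3 | 6,5'-bis(benzyloxy)-2'-hydroxy-3,7,4'-trimethoxyflavone | COc1cc(O)c(-c2oc3cc(OC)c(OCc4ccccc4)cc3c(=O)c2OC)cc1OCc1ccccc1
A9 | alternative 3 | 6-benzyloxy-2-ethynyl-3,7-dimethoxy-4H-chromen-4-one | COc1cc2oc(C#C)c(OC)c(=O)c2cc1OCc1ccccc1
A10 | alternative 3 | pentacarbonyl[benzyloxy(1-methoxyethenyl)carbene]chromium, (CO)5Cr=C(OCH2Ph)C(OCH3)=CH2 | C=C(OC)C(OCc1ccccc1)=[Cr].[C-]#[O+].[C-]#[O+].[C-]#[O+].[C-]#[O+].[C-]#[O+]
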